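**Plan**

- Feature: in the 3-deoxyflavan unit (U; the flavan-3,4-diol unit is L) U-C4 is a CH bearing two different aryl carbons, U-C4a of ring A and L-C6, next to the CH2 U-C3 and the oxygenated U-C2. It is therefore a 1,1-diarylated aryl vinyl ketone in masked form.
- Retrosynthesis: protecting groups come off last. The O1–C2 bond of ring C of U is cut (phenol Mitsunobu), then U-C4–U-C4a and U-C4–L-C6 together (diazonium salt + vinyl ketone + boronic acid). Unit L is cut at its own O1–C2 bond, at the C3/C4 diol (Z-alkene) and at C2–C3 (alkyne + aldehyde).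
- Forward: one ring A aldehyde serves both units. L is assembled as an open chain, its ring C is closed and C6 is borylated. The diazonium salt and the vinyl ketone are made in parallel, the three parts are joined, ring C of U is closed and the protecting groups are removed.
- Stereochemistry: L-C2 comes from a BINOL–Ti alkynylzinc addition. L-C3 and L-C4 are relayed from it by syn-dihydroxylation of the Z-alkene, and L-C2 is inverted on ring closure. U-C4 is set by the chiral phosphate in the key step. U-C2 comes from a CBS reduction and is inverted on ring closure.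

Key step: step 20

Assumption: the sense of induction of (R)-BINOL in step 4 is taken from the closest model reactions and would be confirmed first; the antipodal catalyst is used if it proves opposite. For the BINAM-derived phosphate in step 20, the sense of induction would be established first.

**Route**

Step 1
Reactants: 1 2,3,4-trihydroxybenzaldehyde
Product: 2 3,4-bis(benzyloxy)-2-hydroxybenzaldehyde
Conditions: BnBr (2.1 equiv), K2CO3 (2.1 equiv), DMF, 0 °C to rt
Reagents that add atoms: benzyl bromide, BrCc1ccccc1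
Why: Regioselective Williamson etherification, in which the 2-hydroxyl is held in a hydrogen bond to the formyl group and should remain free while the 4- and 3-hydroxyls are benzylated.

Step 2
Reactants: 2 3,4-bis(benzyloxy)-2-hydroxybenzaldehyde
Product: 3 3,4-bis(benzyloxy)-2-(triisopropylsilyloxy)benzaldehyde
Conditions: TIPSCl, imidazole, DMAP (cat.), DMF, rt to 40 °C
Reagents that add atoms: triisopropylsilyl chloride, CC(C)[Si](Cl)(C(C)C)C(C)C
Why: Silylation of a phenol, giving a hindered aryl silyl ether that should survive the organometallic steps and fall together with the second silyl group in step 9.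

Step 3
Reactants: 3 3,4-bis(benzyloxy)-2-(triisopropylsilyloxy)benzaldehyde
Product: 4 [2,3-bis(benzyloxy)-6-ethynylphenoxy]triisopropylsilane
Conditions: TMSCHN2, n-BuLi, THF, −78 °C to rt
Reagents that add atoms: trimethylsilyldiazomethane, C[Si](C)(C)C=[N+]=[N-]
Why: Colvin rearrangement (one-carbon homologation of an aryl aldehyde to the terminal alkyne), run under aprotic conditions that should leave the aryl silyl ether intact.

Step 4
Reactants: 4 [2,3-bis(benzyloxy)-6-ethynylphenoxy]triisopropylsilane; 5 4-(benzyloxy)benzaldehyde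
Product: 7 (S)-1-[4-(benzyloxy)phenyl]-3-[3,4-bis(benzyloxy)-2-(triisopropylsilyloxy)phenyl]prop-2-yn-1-ol, via alkynylzinc 6 (not isolated)
Conditions: Et2Zn, toluene, reflux; then (R)-BINOL (20 mol %), Ti(OiPr)4 (50 mol %), CH2Cl2, rt; then 5
Reagents that add atoms: none
Why: BINOL–Ti(OiPr)4-catalysed enantioselective addition of an alkynylzinc to an aromatic aldehyde, in which the chiral titanium binaphtholate selects the aldehyde face and sets the future L-C2 as the (S)-carbinol.

Step 5
Reactants: 7 (S)-propargylic alcohol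
Product: 8 (R,Z)-1-[4-(benzyloxy)phenyl]-3-[3,4-bis(benzyloxy)-2-(triisopropylsilyloxy)phenyl]prop-2-en-1-ol
Conditions: H2 (1 atm), Pd/CaCO3 poisoned with Pb(OAc)2 (Lindlar catalyst), quinoline, EtOAc, rt
Reagents that add atoms: none
Why: Lindlar semihydrogenation adds hydrogen cis to the alkyne and should stop at the Z-alkene without touching the aryl benzyl ethers (the descriptor changes from S to R only through the priority change).

Step 6
Reactants: 8 (R,Z)-allylic alcohol
Product: 9 (R,Z)-tert-butyldimethylsilyl ether of 8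
Conditions: TBSCl, imidazole, DMF, rt
Reagents that add atoms: tert-butyldimethylsilyl chloride, CC(C)(C)[Si](C)(C)Cl
Why: Silylation of the secondary alcohol, which keeps this oxygen apart from the diol made next and provides the ether that directs the osmylation.

Step 7
Reactants: 9 (R,Z)-allylic silyl ether
Product: 10 (1R,2R,3S)-1-[3,4-bis(benzyloxy)-2-(triisopropylsilyloxy)phenyl]-3-[4-(benzyloxy)phenyl]-3-(tert-butyldimethylsilyloxy)propane-1,2-diol
Conditions: OsO4 (3 mol %), NMO, acetone/H2O, 0 °C to rt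
Reagents that add atoms: N-methylmorpholine N-oxide, C[N+]1([O-])CCOCC1; water, O; OsO4 as catalytic oxygen carrier, O=[Os](=O)(=O)=O
Why: Stereospecific syn-dihydroxylation of the Z-alkene gives the erythro diol, and attack anti to the allylic silyloxy group in the conformer fixed by allylic 1,3-strain (the usual erythro preference in osmylation of allylic ethers) should place the adjacent new centre anti to the carbinol centre.

Step 8
Reactants: 10 diol
Product: 11 (4R,5R)-4-[3,4-bis(benzyloxy)-2-(triisopropylsilyloxy)phenyl]-5-{(S)-[4-(benzyloxy)phenyl](tert-butyldimethylsilyloxy)methyl}-2,2-dimethyl-1,3-dioxolane (cis)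
Conditions: 2-methoxypropene, pyridinium tosylate (cat.), CH2Cl2, 0 °C
Reagents that add atoms: 2-methoxypropene, COC(C)=C
Why: Acetalisation of the only free 1,2-diol under very mild acid catalysis should give the cis-dioxolane without ionising the benzylic C–O bond.

Step 9
Reactants: 11 bis-silyl acetonide
Product: 12 2,3-bis(benzyloxy)-6-{(4R,5S)-5-[(S)-[4-(benzyloxy)phenyl](hydroxy)methyl]-2,2-dimethyl-1,3-dioxolan-4-yl}phenol
Conditions: Bu4NF (3 equiv), THF, 0 °C to rt
Reagents that add atoms: none
Why: Fluoride-mediated desilylation should remove the aryl triisopropylsilyl and the alkyl tert-butyldimethylsilyl ether in one operation while the acetonide is inert.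

Step 10
Reactants: 12 phenol carbinol
Product: 13 3,4-acetonide of (2R,3R,4R)-7,8-bis(benzyloxy)-2-[4-(benzyloxy)phenyl]chromane-3,4-diol (2,3-cis-3,4-cis)
Conditions: PPh3, diisopropyl azodicarboxylate, toluene, 0 °C to rt
Reagents that add atoms: none
Why: Intramolecular Mitsunobu etherification, in which the phenol displaces the oxyphosphonium group at the benzylic carbinol with inversion and so turns the anti chain into the all-cis chroman with L-C2 as R.

Step 11
Reactants: 13 flavan acetonide
Product: 14 6-bromo derivative of 13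
Conditions: NBS, CH2Cl2, −10 to 0 °C, dark
Reagents that add atoms: N-bromosuccinimide, O=C1CCC(=O)N1Br
Why: Electrophilic aromatic bromination should go to C6, the only free position activated by two oxygens (ortho to the C7 ether, para to the ring oxygen), since C5 has one activating oxygen and a peri substituent.

Step 12
Reactants: 14 aryl bromide
Product: 17 6-boronic acid of 13, via aryllithium 15 (not isolated), via lithium triisopropyl borate 16 (not isolated)
Conditions: n-BuLi, THF, −78 °C; B(OiPr)3, −78 °C to rt; aq. NH4Cl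
Reagents that add atoms: triisopropyl borate, CC(C)OB(OC(C)C)OC(C)C; water, O
Why: Bromine–lithium exchange at low temperature with borate trapping and hydrolysis is the standard route to an arylboronic acid and tolerates benzyl ethers and the acetonide.

Step 13
Reactants: 2 3,4-bis(benzyloxy)-2-hydroxybenzaldehyde
Product: 18 2,3-bis(benzyloxy)-6-formylphenyl 4-methylbenzenesulfonate
Conditions: TsCl, Et3N, DMAP (cat.), CH2Cl2, 0 °C to rt
Reagents that add atoms: 4-toluenesulfonyl chloride, Cc1ccc(cc1)S(Cl)(=O)=O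
Why: Sulfonylation of the phenol, chosen because a tosylate, unlike a silyl, acyl or acetal group, is not made labile by an ortho diazonium group and is inert to zerovalent palladium at room temperature.

Step 14
Reactants: 18 tosyloxy aldehyde
Product: 19 3,4-bis(benzyloxy)-2-(tosyloxy)benzoic acid
Conditions: NaClO2, NaH2PO4, 2-methyl-2-butene, t-BuOH/THF/H2O, rt
Reagents that add atoms: sodium chlorite, [Na+].[O-]Cl=O
Why: Pinnick oxidation converts the aryl aldehyde into the acid, the alkene scavenger protecting the electron-rich ring from chlorination.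

Step 15
Reactants: 19 benzoic acid
Product: 22 2,3-bis(benzyloxy)-6-[(tert-butoxycarbonyl)amino]phenyl 4-methylbenzenesulfonate, via acyl azide 20 (not isolated), via isocyanate 21 (not isolated)
Conditions: (PhO)2P(O)N3, Et3N, toluene, rt to 90 °C; then t-BuOH, 90 °C
Reagents that add atoms: diphenylphosphoryl azide, [N-]=[N+]=NP(=O)(Oc1ccccc1)Oc1ccccc1; tert-butanol, CC(C)(C)O
Why: Curtius rearrangement places nitrogen exactly where the formyl carbon was, so the regiochemistry of ring A is fixed without a nitration.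

Step 16
Reactants: 22 carbamate
Product: 23 6-amino-2,3-bis(benzyloxy)phenyl 4-methylbenzenesulfonate
Conditions: CF3CO2H, CH2Cl2, 0 °C to rt; aq. NaHCO3
Reagents that add atoms: none
Why: Acidolysis of the tert-butyl carbamate liberates the aniline, and an ortho-sulfonyloxy aniline should not undergo O-to-N transfer.

Step 17
Reactants: 23 aniline
Product: 24 3,4-bis(benzyloxy)-2-(tosyloxy)benzenediazonium tetrafluoroborate
Conditions: NOBF4, MeCN, −30 to 0 °C; precipitation with Et2O
Reagents that add atoms: nitrosonium tetrafluoroborate, N#[O+].F[B-](F)(F)F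
Why: Anhydrous diazotisation should give an isolable arenediazonium tetrafluoroborate, stabilised by the para benzyloxy group and carrying only ether and sulfonate substituents.

Step 18
Reactants: 5 4-(benzyloxy)benzaldehyde
Product: 25 1-[4-(benzyloxy)phenyl]prop-2-en-1-ol (racemic)
Conditions: CH2=CHMgBr, THF, −78 to 0 °C
Reagents that add atoms: vinylmagnesium bromide, C=C[Mg]Br
Why: 1,2-Addition of a vinyl Grignard reagent to an aromatic aldehyde.

Step 19
Reactants: 25 allylic alcohol
Product: 26 1-[4-(benzyloxy)phenyl]prop-2-en-1-one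
Conditions: MnO2 (activated, excess), CH2Cl2, rt; used at once
Reagents that add atoms: none
Why: MnO2 oxidation of an allylic benzylic alcohol gives the aryl vinyl ketone under neutral conditions that should limit polymerisation.

Step 20
Reactants: 24 diazonium tetrafluoroborate (1.3 equiv); 26 aryl vinyl ketone; 17 boronic acid (2 equiv)
Product: 27 (3S)-1-[4-(benzyloxy)phenyl]-3-[3,4-bis(benzyloxy)-2-(tosyloxy)phenyl]-3-(C6 of the L acetonide 13)propan-1-one
Conditions: Pd2(dba)3 (5 mol %), BINAM-derived phosphoric acid (N,N'-diaryl phosphoric diamide, 10 mol %; the enantiomer that gives (3S)-27), Na2CO3, Et2O/toluene, 0 °C to rt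
Reagents that add atoms: none
Why: Proposed new method: zerovalent palladium adds oxidatively to 24, carried into the organic phase as its chiral phosphate ion pair, and the cationic aryl–Pd inserts 26 with the aryl group on the terminal carbon; β-hydride elimination and re-addition of Pd–H with reversed regiochemistry give the π-benzyl–Pd at U-C4, and transmetalation from 17 with reductive elimination forms U-C4–L-C6. The closest known reaction type is the Pd2(dba)3-catalysed three-component 1,1-diarylation of acrylates with arenediazonium salts and arylboronic acids under chiral anion phase transfer, a Heck–Matsuda insertion relayed to a Suzuki–Miyaura coupling. No ring closes. U-C4, the one new stereocentre, is fixed in the reductive elimination from the π-benzyl–Pd phosphate ion pair, so the phosphate must override any bias of the distant centres of 17. The step needs 1,1-diarylation to win over the plain Heck, reductive Heck and biaryl products; the para benzyloxy group of ring A stabilises the benzylic palladium, the excess of 17 and the weak base favour transmetalation over loss of Pd–H, and the diazonium group reacts far faster than the aryl tosylate.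

Step 21
Reactants: 27 β,β-diaryl ketone
Product: 28 (1R,3S)-alcohol from 27
Conditions: (S)-2-methyl-CBS-oxazaborolidine (0.3 equiv), BH3·SMe2, THF, −20 °C; MeOH
Reagents that add atoms: none
Why: Corey–Bakshi–Shibata reduction of an aryl alkyl ketone, in which the (S)-oxazaborolidine delivers hydride to give the (R)-carbinol under catalyst control, the remote U-C4 centre having little influence.

Step 22
Reactants: 28 tosyloxy alcohol
Product: 29 phenol from 28 (tosyl group removed; carbinol R; U-C4 unchanged in space, CIP R after the priority change)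
Conditions: KOH, EtOH/THF/H2O, 70 °C
Reagents that add atoms: none
Why: Hydrolysis of the aryl sulfonate by hydroxide attack at sulfur frees the ring A phenol and spares benzyl ethers, acetonide and the carbinol.

Step 23
Reactants: 29 phenol carbinol
Product: 30 heptabenzyl ether 3,4-acetonide of the target (U: 2S, 2,4-trans)
Conditions: PPh3, diisopropyl azodicarboxylate, toluene, 0 °C
Reagents that add atoms: none
Why: Intramolecular Mitsunobu etherification closes ring C of U with inversion at the (R)-carbinol, giving U-C2 as S and the 2,4-trans flavan, the apolar solvent and low temperature disfavouring ionisation of the 4-benzyloxybenzylic centre.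

Step 24
Reactants: 30 acetonide
Product: 31 heptabenzyl ether of the target (L 3,4-diol free)
Conditions: AcOH/THF/H2O (3:1:1), 40 °C, stopped at full conversion
Reagents that add atoms: none
Why: Acid-catalysed acetal hydrolysis proceeds through the acetone-derived oxocarbenium ion, which should form much faster than the L-C4 benzylic cation, so the cis diol is expected with its configuration intact.

Step 25
Reactants: 31 heptabenzyl ether
Product: 32 (2S,4S)-2-(4-hydroxyphenyl)-4-[(2R,3R,4R)-3,4,7,8-tetrahydroxy-2-(4-hydroxyphenyl)chroman-6-yl]chromane-7,8-diol (target)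
Conditions: H2 (1 atm), Pd(OH)2/C, EtOAc/MeOH, rt
Reagents that add atoms: none
Why: Hydrogenolysis of the seven aryl benzyl ethers under neutral conditions, where benzylic alcohols and the chroman C2–O bonds are cleaved much more slowly.

**Compound list**

1 | 2,3,4-trihydroxybenzaldehyde | O=Cc1ccc(O)c(O)c1O | starting material
2 | 3,4-bis(benzyloxy)-2-hydroxybenzaldehyde | O=Cc1ccc(OCc2ccccc2)c(OCc2ccccc2)c1O | intermediate
3 | 3,4-bis(benzyloxy)-2-(triisopropylsilyloxy)benzaldehyde | O=Cc1ccc(OCc2ccccc2)c(OCc2ccccc2)c1O[Si](C(C)C)(C(C)C)C(C)C | intermediate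
4 | [2,3-bis(benzyloxy)-6-ethynylphenoxy]triisopropylsilane | C#Cc1ccc(OCc2ccccc2)c(OCc2ccccc2)c1O[Si](C(C)C)(C(C)C)C(C)C | intermediate
5 | 4-(benzyloxy)benzaldehyde | O=Cc1ccc(OCc2ccccc2)cc1 | starting material
6 | ethyl{[3,4-bis(benzyloxy)-2-(triisopropylsilyloxy)phenyl]ethynyl}zinc | CC[Zn]C#Cc1ccc(OCc2ccccc2)c(OCc2ccccc2)c1O[Si](C(C)C)(C(C)C)C(C)C | intermediate (not isolated)
7 | (S)-1-[4-(benzyloxy)phenyl]-3-[3,4-bis(benzyloxy)-2-(triisopropylsilyloxy)phenyl]prop-2-yn-1-ol | O[C@@H](c1ccc(OCc2ccccc2)cc1)C#Cc1ccc(OCc2ccccc2)c(OCc2ccccc2)c1O[Si](C(C)C)(C(C)C)C(C)C | intermediate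
8 | (R,Z)-1-[4-(benzyloxy)phenyl]-3-[3,4-bis(benzyloxy)-2-(triisopropylsilyloxy)phenyl]prop-2-en-1-ol | O[C@@H](c1ccc(OCc2ccccc2)cc1)/C=C\c1ccc(OCc2ccccc2)c(OCc2ccccc2)c1O[Si](C(C)C)(C(C)C)C(C)C | intermediate
9 | (R,Z)-tert-butyldimethylsilyl ether of 8 | CC(C)(C)[Si](C)(C)O[C@@H](c1ccc(OCc2ccccc2)cc1)/C=C\c1ccc(OCc2ccccc2)c(OCc2ccccc2)c1O[Si](C(C)C)(C(C)C)C(C)C | intermediate
10 | (1R,2R,3S)-1-[3,4-bis(benzyloxy)-2-(triisopropylsilyloxy)phenyl]-3-[4-(benzyloxy)phenyl]-3-(tert-butyldimethylsilyloxy)propane-1,2-diol | CC(C)(C)[Si](C)(C)O[C@@H](c1ccc(OCc2ccccc2)cc1)[C@H](O)[C@H](O)c1ccc(OCc2ccccc2)c(OCc2ccccc2)c1O[Si](C(C)C)(C(C)C)C(C)C | intermediate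
11 | (4R,5R)-4-[3,4-bis(benzyloxy)-2-(triisopropylsilyloxy)phenyl]-5-{(S)-[4-(benzyloxy)phenyl](tert-butyldimethylsilyloxy)methyl}-2,2-dimethyl-1,3-dioxolane | CC(C)(C)[Si](C)(C)O[C@@H](c1ccc(OCc2ccccc2)cc1)[C@@H]1OC(C)(C)O[C@@H]1c1ccc(OCc2ccccc2)c(OCc2ccccc2)c1O[Si](C(C)C)(C(C)C)C(C)C | intermediate
12 | 2,3-bis(benzyloxy)-6-{(4R,5S)-5-[(S)-[4-(benzyloxy)phenyl](hydroxy)methyl]-2,2-dimethyl-1,3-dioxolan-4-yl}phenol | O[C@@H](c1ccc(OCc2ccccc2)cc1)[C@@H]1OC(C)(C)O[C@@H]1c1ccc(OCc2ccccc2)c(OCc2ccccc2)c1O | intermediate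
13 | 3,4-acetonide of (2R,3R,4R)-7,8-bis(benzyloxy)-2-[4-(benzyloxy)phenyl]chromane-3,4-diol (2,3-cis-3,4-cis; descriptors of the parent diol) | c1cc2c(c(OCc3ccccc3)c1OCc1ccccc1)O[C@H](c1ccc(OCc3ccccc3)cc1)[C@H](O3)[C@@H]2OC(C)(C)3 | intermediate
14 | 6-bromo derivative of 13 | Brc1cc2c(c(OCc3ccccc3)c1OCc1ccccc1)O[C@H](c1ccc(OCc3ccccc3)cc1)[C@H](O3)[C@@H]2OC(C)(C)3 | intermediate
15 | 6-lithio derivative of 13 | [Li]c1cc2c(c(OCc3ccccc3)c1OCc1ccccc1)O[C@H](c1ccc(OCc3ccccc3)cc1)[C@H](O3)[C@@H]2OC(C)(C)3 | intermediate (not isolated)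
16 | lithium triisopropoxy(aryl)borate from 15 | [Li+].CC(C)O[B-](OC(C)C)(OC(C)C)c1cc2c(c(OCc3ccccc3)c1OCc1ccccc1)O[C@H](c1ccc(OCc3ccccc3)cc1)[C@H](O3)[C@@H]2OC(C)(C)3 | intermediate (not isolated)
17 | 6-boronic acid of 13 | OB(O)c1cc2c(c(OCc3ccccc3)c1OCc1ccccc1)O[C@H](c1ccc(OCc3ccccc3)cc1)[C@H](O3)[C@@H]2OC(C)(C)3 | intermediate
18 | 2,3-bis(benzyloxy)-6-formylphenyl 4-methylbenzenesulfonate | O=Cc1ccc(OCc2ccccc2)c(OCc2ccccc2)c1OS(=O)(=O)c1ccc(C)cc1 | intermediate
19 | 3,4-bis(benzyloxy)-2-(tosyloxy)benzoic acid | OC(=O)c1ccc(OCc2ccccc2)c(OCc2ccccc2)c1OS(=O)(=O)c1ccc(C)cc1 | intermediate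
20 | 3,4-bis(benzyloxy)-2-(tosyloxy)benzoyl azide | [N-]=[N+]=NC(=O)c1ccc(OCc2ccccc2)c(OCc2ccccc2)c1OS(=O)(=O)c1ccc(C)cc1 | intermediate (not isolated)
21 | 2,3-bis(benzyloxy)-6-isocyanatophenyl 4-methylbenzenesulfonate | O=C=Nc1ccc(OCc2ccccc2)c(OCc2ccccc2)c1OS(=O)(=O)c1ccc(C)cc1 | intermediate (not isolated)
22 | 2,3-bis(benzyloxy)-6-[(tert-butoxycarbonyl)amino]phenyl 4-methylbenzenesulfonate | CC(C)(C)OC(=O)Nc1ccc(OCc2ccccc2)c(OCc2ccccc2)c1OS(=O)(=O)c1ccc(C)cc1 | intermediate
23 | 6-amino-2,3-bis(benzyloxy)phenyl 4-methylbenzenesulfonate | Nc1ccc(OCc2ccccc2)c(OCc2ccccc2)c1OS(=O)(=O)c1ccc(C)cc1 | intermediate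
24 | 3,4-bis(benzyloxy)-2-(tosyloxy)benzenediazonium tetrafluoroborate | F[B-](F)(F)F.N#[N+]c1ccc(OCc2ccccc2)c(OCc2ccccc2)c1OS(=O)(=O)c1ccc(C)cc1 | intermediate
25 | 1-[4-(benzyloxy)phenyl]prop-2-en-1-ol (racemic) | OC(C=C)c1ccc(OCc2ccccc2)cc1 | intermediate
26 | 1-[4-(benzyloxy)phenyl]prop-2-en-1-one | C=CC(=O)c1ccc(OCc2ccccc2)cc1 | intermediate
27 | (3S)-1-[4-(benzyloxy)phenyl]-3-[3,4-bis(benzyloxy)-2-(tosyloxy)phenyl]-3-(6-yl of 13)propan-1-one | O=C(c1ccc(OCc2ccccc2)cc1)C[C@@H](c1cc2c(c(OCc3ccccc3)c1OCc1ccccc1)O[C@H](c1ccc(OCc3ccccc3)cc1)[C@H](O3)[C@@H]2OC(C)(C)3)c1ccc(OCc2ccccc2)c(OCc2ccccc2)c1OS(=O)(=O)c1ccc(C)cc1 | intermediate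
28 | (1R,3S)-1-[4-(benzyloxy)phenyl]-3-[3,4-bis(benzyloxy)-2-(tosyloxy)phenyl]-3-(6-yl of 13)propan-1-ol | O[C@@H](c1ccc(OCc2ccccc2)cc1)C[C@@H](c1cc2c(c(OCc3ccccc3)c1OCc1ccccc1)O[C@H](c1ccc(OCc3ccccc3)cc1)[C@H](O3)[C@@H]2OC(C)(C)3)c1ccc(OCc2ccccc2)c(OCc2ccccc2)c1OS(=O)(=O)c1ccc(C)cc1 | intermediate
29 | 2,3-bis(benzyloxy)-6-[(1R,3R)-3-[4-(benzyloxy)phenyl]-3-hydroxy-1-(6-yl of 13)propyl]phenol (same spatial arrangement as 28) | O[C@@H](c1ccc(OCc2ccccc2)cc1)C[C@@H](c1cc2c(c(OCc3ccccc3)c1OCc1ccccc1)O[C@H](c1ccc(OCc3ccccc3)cc1)[C@H](O3)[C@@H]2OC(C)(C)3)c1ccc(OCc2ccccc2)c(OCc2ccccc2)c1O | intermediate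
30 | heptabenzyl ether 3,4-acetonide of the target: (2S,4R)-7,8-bis(benzyloxy)-2-[4-(benzyloxy)phenyl]-4-(6-yl of 13)chromane (2,4-trans) | c1ccccc1COc1ccc([C@@H]2C[C@@H](c3cc4c(c(OCc5ccccc5)c3OCc3ccccc3)O[C@H](c3ccc(OCc5ccccc5)cc3)[C@H](O5)[C@@H]4OC(C)(C)5)c3ccc(OCc4ccccc4)c(OCc4ccccc4)c3O2)cc1 | intermediate
31 | heptabenzyl ether of the target: U (2S,4R by CIP, 2,4-trans), L (2R,3R,4R)-3,4-diol | c1ccccc1COc1ccc([C@@H]2C[C@@H](c3cc4c(c(OCc5ccccc5)c3OCc3ccccc3)O[C@H](c3ccc(OCc5ccccc5)cc3)[C@H](O)[C@@H]4O)c3ccc(OCc4ccccc4)c(OCc4ccccc4)c3O2)cc1 | intermediate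
32 | (2S,4S)-2-(4-hydroxyphenyl)-4-[(2R,3R,4R)-3,4,7,8-tetrahydroxy-2-(4-hydroxyphenyl)chroman-6-yl]chromane-7,8-diol | Oc1ccc([C@@H]2C[C@@H](c3cc4c(c(O)c3O)O[C@H](c3ccc(O)cc3)[C@H](O)[C@@H]4O)c3ccc(O)c(O)c3O2)cc1 | target

**Step count**

Total: 25 steps. Longest linear sequence: 18 steps (steps 1–12, then 20–25).

**Steps most likely to fail**

Step 20. The Pd–H species may leave the chalcone before it re-adds, the palladium enolate may be protonated, or the phosphate ion pair may fail to override the chiral boronic acid, so that Heck product, reductive Heck product or a mixture at U-C4 results. The fallback divides the step into two known reactions. Setting out from 24 and 26, a ligand-free Heck–Matsuda arylation (Pd(OAc)2, NaOAc, MeCN, rt) would give (E)-3-[3,4-bis(benzyloxy)-2-(tosyloxy)phenyl]-1-[4-(benzyloxy)phenyl]prop-2-en-1-one F1. A Hayashi–Miyaura conjugate addition of boronic acid 17 ([RhCl(C2H4)2]2, chiral bicyclo[2.2.2]octadiene ligand of the antipode that gives the (S)-centre, KOH (cat.), dioxane/H2O, 50 °C) would then place the L aryl group on the β-carbon under ligand control and come back to the route at 27.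

Step 7. Osmylation may show poor facial selectivity if the bulky aryl group at the allylic carbon competes with the silyloxy group, giving the 2,3-syn diol beside 10.

Step 24. Ionisation of the L-C4–O bond (a 2,4-dialkoxybenzylic position) may compete with ketal cleavage and scramble L-C4. The fallback accepts the scrambling and repairs it by an oxidation–reduction relay. Setting out from 30, the hydrolysis would be driven to completion (aq. CF3CO2H, THF) to give 31 together with its L-C4 epimer, the 3,4-trans diol F2. Oxidation of the activated benzylic carbinol of the mixture (DDQ, dioxane, rt) would converge on the 2,3-cis-3-hydroxy-4-oxo compound F3. Reduction with NaBH4 (MeOH/THF, −40 °C) should then deliver hydride anti to the axial 3-hydroxyl, the classical conversion of 2,3-cis-dihydroflavonols into 2,3-cis-3,4-cis-diols, and come back to the route at 31.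

**Further compounds**

F1 | step 20 | (E)-3-[3,4-bis(benzyloxy)-2-(tosyloxy)phenyl]-1-[4-(benzyloxy)phenyl]prop-2-en-1-one | O=C(/C=C/c1ccc(OCc2ccccc2)c(OCc2ccccc2)c1OS(=O)(=O)c1ccc(C)cc1)c1ccc(OCc2ccccc2)cc1
F2 | step 24 | L-C4 epimer of 31 (L unit 2R,3R,4S; 3,4-trans diol) | c1ccccc1COc1ccc([C@@H]2C[C@@H](c3cc4c(c(OCc5ccccc5)c3OCc3ccccc3)O[C@H](c3ccc(OCc5ccccc5)cc3)[C@H](O)[C@H]4O)c3ccc(OCc4ccccc4)c(OCc4ccccc4)c3O2)cc1
F3 | step 24 | 4-oxo analogue of 31 (L unit as 2,3-cis-3-hydroxychroman-4-one, 2R,3S) | c1ccccc1COc1ccc([C@@H]2C[C@@H](c3cc4c(c(OCc5ccccc5)c3OCc3ccccc3)O[C@H](c3ccc(OCc5ccccc5)cc3)[C@H](O)C4=O)c3ccc(OCc4ccccc4)c(OCc4ccccc4)c3O2)cc1
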